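**Plan**

Ring positions used below: C-1 carbonyl, C-2 CH=, C-3 C(CH3)=, C-4 CHOH, C-5 CH carrying the geranylgeranyl chain, C-6 CH2.
Retrosynthesis: an acyl helper (oxazolidinone carbonyl) is placed on C-6, then the C-4–C-5 and C-6–C-1 ring bonds are cut together. The γ-hydroxy-enone C-1(=O)–C-2=C-3(CH3)–C-4(OH) is read as 4-methylbutenolide whose lactone carbonyl has been handed from the C-4 oxygen to C-6; C-5/C-6 with the chain are an (E)-enoyl imide, cut further between the geranylgeranyl CH2 and the enoyl β-carbon.
Forward: the chain is joined first (Stille coupling), the only ring is then built in one flask by vinylogous Mukaiyama–Michael addition of 4-methyl-2-silyloxyfuran followed by Dieckmann-type O-to-C acyl transfer, and the helper leaves by imide cleavage and decarboxylation.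
Stereochemistry: C-5 comes from the chiral bis(oxazoline) complex of divalent copper (enoyl face), C-4 from the anti (endo-like) topicity of the same addition, which becomes the cis C-4/C-5 relationship; the three E olefins come unchanged from geranylgeraniol.

Key step: step 6

Remark: ethyl (E)-3-(tributylstannyl)prop-2-enoate is taken as a catalogue reagent; hydrostannation of ethyl propiolate would otherwise supply it.
Remark: the ring carbon between the ketone and the acyl group of the β-dicarbonyl intermediates is configurationally labile and is drawn without configuration.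
Remark: (S,S)-tBu-box is 2,2'-(propane-2,2-diyl)bis[(4S)-4-tert-butyl-4,5-dihydrooxazole].

**Route**

Step 1
Reactants: 1 (2E,6E,10E)-3,7,11,15-tetramethylhexadeca-2,6,10,14-tetraen-1-ol (geranylgeraniol)
Product: 2 (2E,6E,10E)-1-bromo-3,7,11,15-tetramethylhexadeca-2,6,10,14-tetraene (geranylgeranyl bromide)
Conditions: PBr3 (0.4 equiv), Et2O, −10 °C; used crude
Reagents that add atoms: phosphorus tribromide BrP(Br)Br
Why: Bromination of a primary allylic alcohol with PBr3 (SN2 displacement of the phosphite leaving group by bromide) at low temperature should give the primary allylic bromide without allylic transposition, so the 2E geometry is retained.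

Step 2
Reactants: 3 ethyl (E)-3-(tributylstannyl)prop-2-enoate
Product: 4 (E)-3-(tributylstannyl)prop-2-enoic acid
Conditions: LiOH·H2O, THF/H2O, 20 °C; cold dilute HCl to pH 4
Reagents that add atoms: lithium hydroxide [Li+].[OH-]
Why: Ester saponification; the alkenyl–tin bond and the E geometry are stable to aqueous LiOH, and mild acidification avoids protodestannylation.

Step 3
Reactants: 4 (E)-3-(tributylstannyl)prop-2-enoic acid, 5 oxazolidin-2-one
Product: 7 3-[(E)-3-(tributylstannyl)prop-2-enoyl]oxazolidin-2-one, via mixed pivalic anhydride 6 (not isolated)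
Conditions: PivCl, Et3N, THF, −20 °C; then 5, LiCl, 20 °C
Reagents that add atoms: none
Why: N-Acylation of oxazolidin-2-one through the mixed pivalic anhydride (mixed-anhydride imide formation assisted by LiCl), in which the nucleophile attacks the less hindered alkenoyl carbonyl and not the pivaloyl carbonyl.

Step 4
Reactants: 2 geranylgeranyl bromide, 7 3-[(E)-3-(tributylstannyl)prop-2-enoyl]oxazolidin-2-one
Product: 8 3-[(2E,5E,9E,13E)-6,10,14,18-tetramethylnonadeca-2,5,9,13,17-pentaenoyl]oxazolidin-2-one
Conditions: Pd2(dba)3 (2.5 mol %), AsPh3 (10 mol %), NMP, 25 °C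
Reagents that add atoms: none
Why: Stille coupling of an allylic bromide with an alkenylstannane, in which the syn-η3-allylpalladium intermediate should be joined at its primary terminus with retention of both olefin geometries, giving the skipped 2E,5E-diene under neutral conditions.

Step 5
Reactants: 9 4-methylfuran-2(5H)-one
Product: 10 trimethyl[(4-methylfuran-2-yl)oxy]silane (4-methyl-2-(trimethylsilyloxy)furan)
Conditions: TMSOTf, Et3N, Et2O, 0 °C; distilled, used fresh
Reagents that add atoms: trimethylsilyl trifluoromethanesulfonate C[Si](C)(C)OS(=O)(=O)C(F)(F)F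
Why: Soft enolisation and O-silylation of the butenolide (silyl dienol ether formation) is driven by the aromaticity of the 2-silyloxyfuran.

Step 6
Reactants: 8 3-[(2E,5E,9E,13E)-6,10,14,18-tetramethylnonadeca-2,5,9,13,17-pentaenoyl]oxazolidin-2-one, 10 4-methyl-2-(trimethylsilyloxy)furan (1.5 equiv)
Product: 12 3-{[(5S,6S)-5-hydroxy-4-methyl-2-oxo-6-[(2E,6E,10E)-3,7,11,15-tetramethylhexadeca-2,6,10,14-tetraen-1-yl]cyclohex-3-en-1-yl]carbonyl}oxazolidin-2-one, via butenolide Michael adduct 11 (not isolated)
Conditions: Cu(OTf)2 (10 mol %), (S,S)-tBu-box (11 mol %), (CF3)2CHOH (1.1 equiv), 4 Å MS, CH2Cl2, −40 °C; then same flask: iPr2NEt (3 equiv), TiCl4 (1.3 equiv), −78 to 0 °C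
Reagents that add atoms: none
Why: The square-planar chelate of imide 8 with the divalent copper bis(oxazoline) complex is attacked at its β-carbon by C5 of silyloxyfuran 10 in a vinylogous Mukaiyama–Michael addition, the reaction type established for 2-silyloxyfurans with 3-alkenoyloxazolidin-2-ones; this forms the C-4–C-5 ring bond and, after silyl transfer to (CF3)2CHOH, gives butenolide 11. Chelation-directed soft enolisation of the imide with TiCl4/iPr2NEt then lets the titanium enolate carbon (C-6) add to the lactone carbonyl (C-1), a titanium-mediated Dieckmann condensation that mirrors the second half of a Hauser–Kraus-type Michael–Dieckmann annulation; the bridged hemiketal opens by C–O cleavage to the C-1 ketone and the C-4 alkoxide. The cyclohexenone ring closes by this 6-exo-trig attack on the lactone carbonyl, through a 7-oxabicyclo[2.2.1]heptene intermediate, and is held by formation of the titanium chelate of the β-keto imide. C-5 is set by the catalyst: a tert-butyl group of the (S,S) ligand shields one face of the s-cis enoyl chelate, so the furan should add to the si face of the β-carbon (5S in the target). C-4 is set relative to C-5 by the compact, Diels–Alder-like (endo) alignment of the furan over the enoyl unit, which should give the anti adduct and thus the cis relationship of the C-4 oxygen and the C-5 side chain on the ring (4S). The step needs γ- and 1,4-selective attack of the furan, which the 2-silyloxyfuran and the bidentate acceptor provide, and enolisation at the imide CH2 in preference to the butenolide γ-hydrogen (which would scramble C-4), which the chelating imide secures under soft enolisation; forming the first bond without base also spares the doubly allylic CH2 of 8.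

Step 7
Reactants: 12 3-{[(5S,6S)-5-hydroxy-4-methyl-2-oxo-6-[(2E,6E,10E)-3,7,11,15-tetramethylhexadeca-2,6,10,14-tetraen-1-yl]cyclohex-3-en-1-yl]carbonyl}oxazolidin-2-one
Product: 15 (4S,5S)-4-hydroxy-3-methyl-5-[(2E,6E,10E)-3,7,11,15-tetramethylhexadeca-2,6,10,14-tetraen-1-yl]cyclohex-2-en-1-one, via peroxy acid 13 (not isolated), via β-keto acid 14 (not isolated)
Conditions: LiOH, H2O2 (30 % aq), THF/H2O, 0 °C; Na2SO3 aq; dilute HCl to pH 3, 20 to 40 °C
Reagents that add atoms: none
Why: Hydroperoxide anion attacks the exocyclic imide carbonyl (LiOOH cleavage of an N-acyloxazolidinone), sulfite reduces the percarboxylate before acidification, and the liberated β-keto acid decarboxylates through its cyclic six-membered transition state; neither stereocentre is α to a carbonyl, so both should be kept.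

**Compound list**

1 | (2E,6E,10E)-3,7,11,15-tetramethylhexadeca-2,6,10,14-tetraen-1-ol (geranylgeraniol) | CC(C)=CCC/C(C)=C/CC/C(C)=C/CC/C(C)=C/CO | starting material
2 | (2E,6E,10E)-1-bromo-3,7,11,15-tetramethylhexadeca-2,6,10,14-tetraene | CC(C)=CCC/C(C)=C/CC/C(C)=C/CC/C(C)=C/CBr | intermediate
3 | ethyl (E)-3-(tributylstannyl)prop-2-enoate | CCOC(=O)/C=C/[Sn](CCCC)(CCCC)CCCC | starting material
4 | (E)-3-(tributylstannyl)prop-2-enoic acid | OC(=O)/C=C/[Sn](CCCC)(CCCC)CCCC | intermediate
5 | oxazolidin-2-one | O=C1NCCO1 | starting material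
6 | (E)-3-(tributylstannyl)prop-2-enoic 2,2-dimethylpropanoic anhydride | CC(C)(C)C(=O)OC(=O)/C=C/[Sn](CCCC)(CCCC)CCCC | intermediate
7 | 3-[(E)-3-(tributylstannyl)prop-2-enoyl]oxazolidin-2-one | O=C(/C=C/[Sn](CCCC)(CCCC)CCCC)N1CCOC1=O | intermediate
8 | 3-[(2E,5E,9E,13E)-6,10,14,18-tetramethylnonadeca-2,5,9,13,17-pentaenoyl]oxazolidin-2-one | CC(C)=CCC/C(C)=C/CC/C(C)=C/CC/C(C)=C/C/C=C/C(=O)N1CCOC1=O | intermediate
9 | 4-methylfuran-2(5H)-one | CC1=CC(=O)OC1 | starting material
10 | trimethyl[(4-methylfuran-2-yl)oxy]silane | Cc1coc(O[Si](C)(C)C)c1 | intermediate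
11 | 3-{(3S,5E,9E,13E)-6,10,14,18-tetramethyl-3-[(2S)-3-methyl-5-oxo-2,5-dihydrofuran-2-yl]nonadeca-5,9,13,17-tetraenoyl}oxazolidin-2-one | CC(C)=CCC/C(C)=C/CC/C(C)=C/CC/C(C)=C/C[C@@H](CC(=O)N1CCOC1=O)[C@@H]2OC(=O)C=C2C | intermediate
12 | 3-{[(5S,6S)-5-hydroxy-4-methyl-2-oxo-6-[(2E,6E,10E)-3,7,11,15-tetramethylhexadeca-2,6,10,14-tetraen-1-yl]cyclohex-3-en-1-yl]carbonyl}oxazolidin-2-one | CC(C)=CCC/C(C)=C/CC/C(C)=C/CC/C(C)=C/C[C@H]1C(C(=O)N2CCOC2=O)C(=O)C=C(C)[C@H]1O | intermediate
13 | (5S,6S)-5-hydroxy-4-methyl-2-oxo-6-[(2E,6E,10E)-3,7,11,15-tetramethylhexadeca-2,6,10,14-tetraen-1-yl]cyclohex-3-ene-1-carboperoxoic acid | CC(C)=CCC/C(C)=C/CC/C(C)=C/CC/C(C)=C/C[C@H]1C(C(=O)OO)C(=O)C=C(C)[C@H]1O | intermediate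
14 | (5S,6S)-5-hydroxy-4-methyl-2-oxo-6-[(2E,6E,10E)-3,7,11,15-tetramethylhexadeca-2,6,10,14-tetraen-1-yl]cyclohex-3-ene-1-carboxylic acid | CC(C)=CCC/C(C)=C/CC/C(C)=C/CC/C(C)=C/C[C@H]1C(C(=O)O)C(=O)C=C(C)[C@H]1O | intermediate
15 | (4S,5S)-4-hydroxy-3-methyl-5-[(2E,6E,10E)-3,7,11,15-tetramethylhexadeca-2,6,10,14-tetraen-1-yl]cyclohex-2-en-1-one | CC(C)=CCC/C(C)=C/CC/C(C)=C/CC/C(C)=C/C[C@H]1CC(=O)C=C(C)[C@H]1O | target

**Step count and risks**

Total step count: 7. Longest linear sequence: 5 (steps 2, 3, 4, 6, 7).

Most likely to fail, step 6: in the second stage, enolisation may occur at the butenolide γ-position instead of the imide α-position (loss of configuration at the carbinol carbon), the acyl transfer may be slower than retro-Michael cleavage, or TiCl4 may start cationic cyclisation of the polyene chain; in the first stage the long β-substituent may lower facial or anti selectivity. The fallback separates the two bond formations and closes the ring at the ester level. It sets out from 8 and 10, stops after the copper-catalysed stage and isolates butenolide 11. Compound 11 is transesterified with the bromomagnesium alkoxide of 2-(trimethylsilyl)ethanol (alcohol and MeMgBr, THF, 0 °C) to 2-(trimethylsilyl)ethyl (3S,5E,9E,13E)-6,10,14,18-tetramethyl-3-[(2S)-3-methyl-5-oxo-2,5-dihydrofuran-2-yl]nonadeca-5,9,13,17-tetraenoate F1. A classical Dieckmann condensation of its ester enolate onto the lactone carbonyl (LiN(SiMe3)2, THF, −78 to −20 °C) should give 2-(trimethylsilyl)ethyl (5S,6S)-5-hydroxy-4-methyl-2-oxo-6-[(2E,6E,10E)-3,7,11,15-tetramethylhexadeca-2,6,10,14-tetraen-1-yl]cyclohex-3-ene-1-carboxylate F2. Tetrabutylammonium fluoride (THF, 20 °C) cleaves the silylethyl ester, and the fallback comes back to the route at β-keto acid 14, which decarboxylates to 15.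

Second, step 7: alkaline hydrogen peroxide may attack the β-dicarbonyl unit or the enone (oxidative or retro-Claisen cleavage, Weitz–Scheffer epoxidation), or hydroxide may open the oxazolidinone ring instead of the exocyclic carbonyl. The fallback avoids peroxide and strong base. It sets out from 12, which is transesterified with allyl alcohol (DMAP catalysis, toluene, 80 °C) to prop-2-en-1-yl (5S,6S)-5-hydroxy-4-methyl-2-oxo-6-[(2E,6E,10E)-3,7,11,15-tetramethylhexadeca-2,6,10,14-tetraen-1-yl]cyclohex-3-ene-1-carboxylate F3. Tsuji–Trost deallylation with decarboxylation (Pd(PPh3)4 as the zerovalent palladium source, morpholine, THF, 20 °C) then comes back to the route at 15.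

Third, step 4: the skipped 2,5-diene may isomerise into conjugation through a palladium hydride or by deprotonation of its doubly activated CH2, the allyl terminus may scramble E/Z through η3–η1 interconversion, and transmetalation of the acceptor-substituted stannane may be slow. The fallback moves the carbonyl-bearing carbons to an olefin metathesis. It sets out from 2, which is coupled with the more reactive Bu3SnCH=CH2 (Pd2(dba)3, AsPh3, NMP, 25 °C) to the unactivated (4E,8E,12E)-5,9,13,17-tetramethyloctadeca-1,4,8,12,16-pentaene F4. Cross-metathesis of its terminal vinyl group with 3-acryloyloxazolidin-2-one (second-generation Hoveyda–Grubbs catalyst, CH2Cl2, 40 °C) comes back to the route at 8.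

Further compounds
F1 | step 6 | 2-(trimethylsilyl)ethyl (3S,5E,9E,13E)-6,10,14,18-tetramethyl-3-[(2S)-3-methyl-5-oxo-2,5-dihydrofuran-2-yl]nonadeca-5,9,13,17-tetraenoate | CC(C)=CCC/C(C)=C/CC/C(C)=C/CC/C(C)=C/C[C@@H](CC(=O)OCC[Si](C)(C)C)[C@@H]1OC(=O)C=C1C
F2 | step 6 | 2-(trimethylsilyl)ethyl (5S,6S)-5-hydroxy-4-methyl-2-oxo-6-[(2E,6E,10E)-3,7,11,15-tetramethylhexadeca-2,6,10,14-tetraen-1-yl]cyclohex-3-ene-1-carboxylate | CC(C)=CCC/C(C)=C/CC/C(C)=C/CC/C(C)=C/C[C@H]1C(C(=O)OCC[Si](C)(C)C)C(=O)C=C(C)[C@H]1O
F3 | step 7 | prop-2-en-1-yl (5S,6S)-5-hydroxy-4-methyl-2-oxo-6-[(2E,6E,10E)-3,7,11,15-tetramethylhexadeca-2,6,10,14-tetraen-1-yl]cyclohex-3-ene-1-carboxylate | CC(C)=CCC/C(C)=C/CC/C(C)=C/CC/C(C)=C/C[C@H]1C(C(=O)OCC=C)C(=O)C=C(C)[C@H]1O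
F4 | step 4 | (4E,8E,12E)-5,9,13,17-tetramethyloctadeca-1,4,8,12,16-pentaene | CC(C)=CCC/C(C)=C/CC/C(C)=C/CC/C(C)=C/CC=C
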